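## Structural features

The target is a deoxybenzoin: ring A (4-methoxyphenyl) carries the ketone C=O, which is joined through a single CH2 group to C1' of ring B. Ring B is a tetrasubstituted benzene with the CH2 at C1', hydroxyl groups at C3' and C5', and a 4-methylpentanoyl ketone at C4', i.e. a 2-acylresorcinol with a carbon branch para to the acyl group. There is no stereocentre and no stereogenic double bond, so every selectivity question is one of regio- or chemoselectivity. The fragile sites are the doubly activated CH2 between ring B and the aryl ketone (enolisable, easily oxidised), the two free phenols, and the methyl ether of ring A. That ether must survive while ring B ends with free OH groups, which makes a final global O-demethylation unattractive. The real difficulty is C4': an acyl group between two oxygen-bearing carbons, whereas electrophilic substitution of a 5-substituted resorcinol goes to C2'/C6', and a carbanion at C4' cannot coexist with the enolisable deoxybenzoin ketone. The feature exploited is that the array C3'(O)–C4'(acyl)–C5'(O) with a carbon branch at C1' is the dehydro form of a 2-acyl-5-substituted cyclohexane-1,3-dione, in which C4' is the only nucleophilic ring carbon. Ring B can therefore be built from open-chain pieces through the bonds C1'–C2' and C3'–C4' instead of being bought, and the CH2–C(=O) unit next to ring A is the hydration pattern of an alkyne polarised by the para-methoxy group.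

## Logic of the disconnections

16 ⇒ 15. No C–C bond is cut. Ring B is taken back by two hydrogens (at C1' and C2') to the cyclohexane-1,3-dione oxidation level. The reason is that at this level the two oxygens and the acyl group are already in place and the phenols arise simply by tautomerisation, so no O-protecting group is ever needed. The demand on the forward step is a dehydrogenation that touches only the ring and spares both side-chain ketones and the aryl ether.

15 ⇒ 14. The C(=O)–CH2 pair next to ring A is returned to a C≡C bond. The alkyne is a base-stable, non-enolisable mask for the ketone, which would otherwise bring an acidic CH2 and a second electrophile into the ring-forming chemistry. The demand is that water adds at the alkyne carbon bonded to ring A. The para-methoxy group secures this.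

14 ⇒ 11 + 12. The bond C4'–C(=O) of the acyl group is cut. In 11, C4' lies between two carbonyl groups and is the only nucleophilic carbon, so the regiochemical problem of the target disappears. The demand is C- rather than O-acylation, met by an O→C acyl transfer.

11 ⇒ 6 + 7 (key disconnection). The ring bonds C1'–C2' and C3'–C4' are cut, and a carboxyl group is put back on C2'. Ring B falls apart into an open-chain enynone that supplies C4', C5', C6' and C1' with the side chain, and a three-carbon diester that supplies C2' and C3'. In one sentence: ring B is closed from 6 and 7 by a Michael–Claisen annulation. The gain is a six-membered ring with its complete 1,3-dioxygen/5-carbon pattern from two acyclic, achiral pieces. The demands are 1,4- rather than 1,6-addition to 6, ring closure by attack of the methyl ketone carbon on an ester, and decarboxylation without harm to the alkyne.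

6 ⇒ 4 + 5. The C6'=C1' double bond is cut. A stabilised ylide delivers C4'–C6' onto the aldehyde carbon, which becomes C1'. The alkene geometry is irrelevant because C1' becomes sp3 in the next step.

4 ⇒ 1. The bond between the alkyne carbon and the formyl carbon (future C1') is cut, leading back to a purchased terminal aryl alkyne and a one-carbon formyl donor.

## Other disconnections considered

Alternative 1: (the first that comes to mind) Ring B is bought and the bond C4'–C(=O) is cut by directed ortho-metalation. Silyl ether A1 would be lithiated between its two MOM-oxy groups and acylated with Weinreb amide A2 to give ketone A3. The benzylic carbon of A3 would then have to be advanced to the aryl ketone over several steps (desilylation, activation, coupling with a masked 4-methoxybenzoyl anion, unmasking, MOM removal). The chosen plan is preferred because the deoxybenzoin ketone cannot be present during the lithiation (acidic CH2, electrophilic C=O), which forces a long, fixed order of events. Three protecting groups would be carried only to be removed, and the count would be well above six steps.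

Alternative 2: The same ring bonds are cut, but with the acyl group already on the nucleophile. The dianion of diketone A4 would add through its terminal carbon to C1' of enynoate A5 and close on the ester through its central carbon, giving A6 (identical with 14) in one operation. The chosen plan is preferred on mechanistic grounds. The terminal carbanion of such a dianion is hard and strongly basic, so attack on the ester carbonyl (leading to an open 1,3,5-triketone) and 1,6-addition are expected to compete. A4 also has two different terminal sites, and no irreversible sink sorts these pathways. The one step saved is the C-acylation, which is reliable on its own.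

Alternative 3: Ring B is bought as bromide A7 and joined to ring A by a C(sp2)–C(sp) coupling. A7 would be metalated between the methoxy groups and acylated to A8, then coupled (Sonogashira) with alkyne A9 (identical with 1) to give tolan A10, followed by hydration and two O-demethylations. The chosen plan is preferred because deprotonation of A7 between Br and OMe (leading to aryne formation) competes with the wanted site. The route also ends with the need to cleave two hindered methyl ethers while keeping a third, a differentiation that the chosen plan never creates.

Key step: step 3

Assumption: the target is achiral, so the request for a single enantiomer is met by the constitution alone. β-Di- and β-triketones are written as keto tautomers although they exist largely as enols, and the transient stereocentres of intermediates are not defined because step 6 erases them.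

## Route

Step 1
Reactants: 1 1-ethynyl-4-methoxybenzene
Product: 4 3-(4-methoxyphenyl)prop-2-ynal, via lithium acetylide 2 (not isolated), via lithium hemiaminal alkoxide 3 (not isolated)
Conditions: n-BuLi, THF, −78 °C; DMF, −78 °C to rt; reverse quench into 10% aq. KH2PO4/MTBE, 0 °C
Reagents that add atoms: N,N-dimethylformamide, CN(C)C=O
Why: Formylation of a lithium acetylide with DMF (Bouveault type); adduct 3 is stable until the buffered reverse quench, which protonates the liberated dimethylamine so that it cannot add to the ynal.

Step 2
Reactants: 4 3-(4-methoxyphenyl)prop-2-ynal; 5 1-(triphenyl-λ5-phosphanylidene)propan-2-one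
Product: 6 (3E)-6-(4-methoxyphenyl)hex-3-en-5-yn-2-one
Conditions: CH2Cl2, rt
Reagents that add atoms: none
Why: Wittig olefination of a reactive ynal with a stabilised ylide, which should give the E-enynone; the geometry is of no consequence because this carbon becomes sp3 in step 3.

Step 3
Reactants: 6 (3E)-6-(4-methoxyphenyl)hex-3-en-5-yn-2-one; 7 dimethyl malonate
Product: 11 5-[(4-methoxyphenyl)ethynyl]cyclohexane-1,3-dione, via Michael adduct 8 (not isolated), via cyclic keto ester 9 (not isolated), via cyclic keto acid 10 (not isolated)
Conditions: NaOMe, MeOH, 0 °C to reflux; then 2 M aq. NaOH, 70 °C; then 2 M HCl to pH 2, 55 °C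
Reagents that add atoms: none
Why: The malonate anion adds to C4 of 6 (the enone β-carbon, future C1') to give 8, forming the C1'–C2' bond. Proton exchange then gives the methyl ketone enolate, whose carbon (future C4') attacks one ester carbonyl (future C3') in a 6-exo-trig Claisen (Dieckmann-type) closure with loss of methoxide to give 9. Compound 9 is at once deprotonated to the vinylogous-acid enolate, an irreversible sink that pulls the reversible Michael equilibrium forward. The closest known reaction type is the classical malonate–enone synthesis of 5-substituted cyclohexane-1,3-diones (dimedone synthesis). The selectivity needed is 1,4- over 1,6-addition (attack at the aryl-bearing alkyne carbon); it is secured by the soft, reversibly adding donor and by the fact that only the 1,4-adduct can close a six-membered ring, whereas a 1,6-adduct would require an eight-membered one. Saponification and acidification give 10, a vinylogous β-keto acid that should lose CO2 at about 55 °C, mild enough to leave the anisyl alkyne unhydrated. No stereocentre has to be controlled: the centres of 8–10 are transient and C5 of 11 lies on a mirror plane. The step delivers ring B with both oxygens, the branch at C1' and C4' as its only nucleophilic carbon.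

Step 4
Reactants: 11 5-[(4-methoxyphenyl)ethynyl]cyclohexane-1,3-dione; 12 4-methylpentanoic acid
Product: 14 5-[(4-methoxyphenyl)ethynyl]-2-(4-methylpentanoyl)cyclohexane-1,3-dione, via enol ester 13 (not isolated)
Conditions: DCC, DMAP (1.2 equiv), CH2Cl2, 0 °C to rt; 1 M HCl wash
Reagents that add atoms: none
Why: Carbodiimide activation and DMAP-mediated O-acylation give enol ester 13, which DMAP converts by O→C acyl transfer (Steglich-type, standard for 2-acyl cyclohexane-1,3-diones) into the chelated β-triketone, the thermodynamic sink; C2 is the only carbon nucleophile, so the acyl group can only arrive between the two oxygens.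

Step 5
Reactants: 14 5-[(4-methoxyphenyl)ethynyl]-2-(4-methylpentanoyl)cyclohexane-1,3-dione
Product: 15 5-[2-(4-methoxyphenyl)-2-oxoethyl]-2-(4-methylpentanoyl)cyclohexane-1,3-dione
Conditions: TfOH (20 mol %), H2O (3 equiv), CF3CH2OH, 50 °C
Reagents that add atoms: water, O
Why: Brønsted-acid Markovnikov hydration of an aryl alkyne: protonation at the ring-bonded alkyne carbon gives the vinyl cation stabilised by the 4-methoxyphenyl group, water adds at that carbon and the enol tautomerises to the aryl ketone; C2 of the triketone is blocked, so the ring enol cannot capture the cation at carbon.

Step 6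
Reactants: 15 5-[2-(4-methoxyphenyl)-2-oxoethyl]-2-(4-methylpentanoyl)cyclohexane-1,3-dione
Product: 16 1-{2,6-dihydroxy-4-[2-(4-methoxyphenyl)-2-oxoethyl]phenyl}-4-methylpentan-1-one
Conditions: Hg(OAc)2 (2.1 equiv), NaOAc, AcOH, 110 °C; dilute HCl work-up
Reagents that add atoms: none
Why: Mercury(II) acetate dehydrogenation of a 2-acylcyclohexane-1,3-dione to a 2-acylresorcinol (a known reaction on this class): mercuration of the enolised trione α to a ring carbonyl, loss of mercury and acetic acid across C4–C5 and tautomerisation give the arene, driven by aromatisation and two chelating hydrogen bonds; the oxidant is held near two equivalents to spare the CH2 next to the aryl ketone.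

## Compound list

1 | 1-ethynyl-4-methoxybenzene | COc1ccc(C#C)cc1 | starting material
2 | lithium (4-methoxyphenyl)acetylide | [Li]C#Cc1ccc(OC)cc1 | intermediate
3 | lithium 1-(dimethylamino)-3-(4-methoxyphenyl)prop-2-yn-1-olate (racemic) | CN(C)C(O[Li])C#Cc1ccc(OC)cc1 | intermediate
4 | 3-(4-methoxyphenyl)prop-2-ynal | COc1ccc(C#CC=O)cc1 | intermediate
5 | 1-(triphenyl-λ5-phosphanylidene)propan-2-one | CC(=O)C=P(c1ccccc1)(c1ccccc1)c1ccccc1 | starting material
6 | (3E)-6-(4-methoxyphenyl)hex-3-en-5-yn-2-one | COc1ccc(C#C/C=C/C(C)=O)cc1 | intermediate
7 | dimethyl malonate | COC(=O)CC(=O)OC | starting material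
8 | dimethyl 2-[1-(4-methoxyphenyl)-5-oxohex-1-yn-3-yl]propanedioate (racemic) | COc1ccc(C#CC(CC(C)=O)C(C(=O)OC)C(=O)OC)cc1 | intermediate
9 | methyl 6-[(4-methoxyphenyl)ethynyl]-2,4-dioxocyclohexane-1-carboxylate (racemic, present as sodium enolate) | COC(=O)C1C(C#Cc2ccc(OC)cc2)CC(=O)CC1=O | intermediate
10 | 6-[(4-methoxyphenyl)ethynyl]-2,4-dioxocyclohexane-1-carboxylic acid (racemic, present as disodium salt before acidification) | OC(=O)C1C(C#Cc2ccc(OC)cc2)CC(=O)CC1=O | intermediate
11 | 5-[(4-methoxyphenyl)ethynyl]cyclohexane-1,3-dione | COc1ccc(C#CC2CC(=O)CC(=O)C2)cc1 | intermediate
12 | 4-methylpentanoic acid | CC(C)CCC(O)=O | starting material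
13 | 5-[(4-methoxyphenyl)ethynyl]-3-oxocyclohex-1-en-1-yl 4-methylpentanoate (racemic) | CC(C)CCC(=O)OC1=CC(=O)CC(C#Cc2ccc(OC)cc2)C1 | intermediate
14 | 5-[(4-methoxyphenyl)ethynyl]-2-(4-methylpentanoyl)cyclohexane-1,3-dione (keto form of the enol) | CC(C)CCC(=O)C1C(=O)CC(C#Cc2ccc(OC)cc2)CC1=O | intermediate
15 | 5-[2-(4-methoxyphenyl)-2-oxoethyl]-2-(4-methylpentanoyl)cyclohexane-1,3-dione (keto form of the enol) | CC(C)CCC(=O)C1C(=O)CC(CC(=O)c2ccc(OC)cc2)CC1=O | intermediate
16 | 1-{2,6-dihydroxy-4-[2-(4-methoxyphenyl)-2-oxoethyl]phenyl}-4-methylpentan-1-one | COc1ccc(C(=O)Cc2cc(O)c(C(=O)CCC(C)C)c(O)c2)cc1 | target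

## Step count and least certain steps

Total step count: 6. Longest linear sequence: 6 steps (1 → 4 → 6 → 11 → 14 → 15 → 16).

Step 3 (key step). What may go wrong: addition of the malonate anion at the aryl-bearing alkyne terminus (1,6-addition) without reversal, base-induced propargyl-to-allenyl isomerisation of the adduct, or premature hydration of the electron-rich alkyne during the acidic decarboxylation. Fallback: the de novo ring construction is given up and the dione level is reached by dearomatisation. This fallback does not set out from a numbered intermediate; it starts from purchased (3,5-dihydroxyphenyl)acetic acid F1. F1 would be hydrogenated as its sodium salt (H2, Rh/Al2O3, aq. NaOH, then acid), where uptake should stop at the enolate stage, to give (3,5-dioxocyclohexyl)acetic acid F2. Friedel–Crafts acylation of anisole (methoxybenzene, COc1ccccc1) with F2 in Eaton's reagent should give the para-acylated keto dione 5-[2-(4-methoxyphenyl)-2-oxoethyl]cyclohexane-1,3-dione F3. C-acylation of F3 with 12 under the conditions of step 4 comes back to the route at 15. This path is held in reserve because it returns to the conventional bond set and because its Friedel–Crafts step must tolerate an unprotected enolised dione.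

Step 6. What may go wrong: over-oxidation at the CH2 between ring B and the aryl ketone once the product has formed, or mercuration of the electron-rich resorcinol ring that is not reversed on work-up. Fallback from 15: iodine in refluxing methanol (aromatisation with enol-ether formation) should give the monomethyl ether 1-{2-hydroxy-6-methoxy-4-[2-(4-methoxyphenyl)-2-oxoethyl]phenyl}-4-methylpentan-1-one F4. Chelation-directed cleavage of the methoxy group ortho to the ketone with BCl3 (CH2Cl2, −78 to 0 °C), which should leave the non-chelated ether of ring A alone, then comes back at 16.

Step 5. What may go wrong: acid-promoted retro-Claisen loss of the C2 acyl group from the β-triketone, or sluggish protonation of the alkyne so that decomposition outruns hydration. Fallback from 11: the order is reversed. Compound 11 is hydrated first (HCO2H–H2O 9:1, 90 °C) to 5-[2-(4-methoxyphenyl)-2-oxoethyl]cyclohexane-1,3-dione F5 (identical in structure with F3), and F5 is then C-acylated with 12 (DCC, DMAP), coming back at 15.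

Step 1. What may go wrong: conjugate addition of liberated dimethylamine to the ynal during the quench, or polymerisation of the ynal on isolation. Fallback from 1: the lithium acetylide is trapped with paraformaldehyde to give 3-(4-methoxyphenyl)prop-2-yn-1-ol F6. F6 is then oxidised with MnO2 in CH2Cl2 in the presence of ylide 5, so that the ynal is olefinated as it forms and never isolated, coming back at 6.

## Further compounds

F1 | step 3 | (3,5-dihydroxyphenyl)acetic acid (purchased) | OC(=O)Cc1cc(O)cc(O)c1
F2 | step 3 | (3,5-dioxocyclohexyl)acetic acid | OC(=O)CC1CC(=O)CC(=O)C1
F3 | step 3 | 5-[2-(4-methoxyphenyl)-2-oxoethyl]cyclohexane-1,3-dione | COc1ccc(C(=O)CC2CC(=O)CC(=O)C2)cc1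
F4 | step 6 | 1-{2-hydroxy-6-methoxy-4-[2-(4-methoxyphenyl)-2-oxoethyl]phenyl}-4-methylpentan-1-one | COc1ccc(C(=O)Cc2cc(O)c(C(=O)CCC(C)C)c(OC)c2)cc1
F5 | step 5 | 5-[2-(4-methoxyphenyl)-2-oxoethyl]cyclohexane-1,3-dione | COc1ccc(C(=O)CC2CC(=O)CC(=O)C2)cc1
F6 | step 1 | 3-(4-methoxyphenyl)prop-2-yn-1-ol | COc1ccc(C#CCO)cc1
A1 | alternative 1 | tert-butyl{[3,5-bis(methoxymethoxy)phenyl]methoxy}dimethylsilane | COCOc1cc(CO[Si](C)(C)C(C)(C)C)cc(OCOC)c1
A2 | alternative 1 | N-methoxy-N,4-dimethylpentanamide | CON(C)C(=O)CCC(C)C
A3 | alternative 1 | 1-[4-({[tert-butyl(dimethyl)silyl]oxy}methyl)-2,6-bis(methoxymethoxy)phenyl]-4-methylpentan-1-one | COCOc1cc(CO[Si](C)(C)C(C)(C)C)cc(OCOC)c1C(=O)CCC(C)C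
A4 | alternative 2 | 7-methyloctane-2,4-dione | CC(=O)CC(=O)CCC(C)C
A5 | alternative 2 | methyl (2E)-5-(4-methoxyphenyl)pent-2-en-4-ynoate | COC(=O)/C=C/C#Cc1ccc(OC)cc1
A6 | alternative 2 | 5-[(4-methoxyphenyl)ethynyl]-2-(4-methylpentanoyl)cyclohexane-1,3-dione | CC(C)CCC(=O)C1C(=O)CC(C#Cc2ccc(OC)cc2)CC1=O
A7 | alternative 3 | 1-bromo-3,5-dimethoxybenzene | COc1cc(Br)cc(OC)c1
A8 | alternative 3 | 1-(4-bromo-2,6-dimethoxyphenyl)-4-methylpentan-1-one | COc1cc(Br)cc(OC)c1C(=O)CCC(C)C
A9 | alternative 3 | 1-ethynyl-4-methoxybenzene | COc1ccc(C#C)cc1
A10 | alternative 3 | 1-{2,6-dimethoxy-4-[(4-methoxyphenyl)ethynyl]phenyl}-4-methylpentan-1-one | COc1ccc(C#Cc2cc(OC)c(C(=O)CCC(C)C)c(OC)c2)cc1
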